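Numbering used throughout: core atoms are C1 (quaternary bridgehead carrying the dienyl chain), C2 (methyl carbinol), C3, C4, C5 (oxygen-bearing bridgehead), O6, C7 (OCH2), C8 (carbon carrying the hydroxypropyl chain) and Cx (the CH(CH3)CHO carbon on C5). Compounds are numbered 1–28 as in the steps; 14 is the cyclization precursor, 15 its product, 20 the irone, 23 the sulfone, 28 the target.

## Analysis of the target

The core is a 6-oxabicyclo[3.2.1]octane: a cyclohexane (C1–C2–C3–C4–C5–C8) whose 1,3-related carbons C1 and C5 are tied together by the O6–C7 bridge. C1 is an all-carbon quaternary centre carrying a (3E,5E)-dienyl chain that ends in a cis-2,5,6,6-tetramethylcyclohex-2-enyl ring, C2 is a tertiary methyl carbinol, C5 carries the CH(CH3)CHO branch and C8 a 3-hydroxypropyl chain. There are seven stereocentres: C1 and C5 are coupled by the bridge; the C8 chain lies on the side of the O6–C7 bridge (equatorial in the carbocycle); the C2 methyl is axial, anti to C7; Cx is acyclic and sits next to the fully substituted C5; the two ring centres are remote and come as a pair. The sensitive groups are the α-branched aldehyde (epimerizable), the conjugated diene with its doubly allylic ring hydrogen, and a tertiary alcohol. The three oxygenated chain ends (the C1 chain terminus, Cx and the C8 chain) must be addressed in a fixed order. The hard parts are the contiguous C1 (quaternary), C2 (tertiary carbinol) and C8 centres, the fully substituted C5–O centre, and the relation of the acyclic Cx centre to the core. The strategy rests on one feature: C1 lies between C2 and C7, which can both be carbonyl carbons (ketone and lactone), so C1 is the α-carbon of a β-keto ester, and it is 1,3 to the tertiary C5–O bond. A radical at C1 that adds to C8 of a C5=C8 alkene therefore leaves an oxidizable centre at C5 exactly where the C7 carboxyl oxygen can capture it.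

## Retrosynthetic reasoning

From 28 back to 25: the aldehyde at Cx is formed last but one, because it is the only epimerizable centre. So 28 comes from its silyl ether 27 by fluoride cleavage under buffered conditions, 27 from the primary alcohol 26 by a mild oxidation, and 26 from 25 by selective removal of the more labile of two silyl ethers. What is gained is a fixed order of unveiling: Cx first, the C8 chain last.

From 25 to 24: the C2–CH3 bond is cut, which leads to the ketone 24. It is cut this late because a tertiary C2 alcohol present earlier would sit 1,5 to the chain aldehyde needed for the olefination and would close to a lactol; a carbonyl at C2 avoids this. The forward reaction must deliver the methyl group axially, anti to the C7 bridge.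

From 24 to 19 and 23: the trisubstituted alkene of the diene is cut by a Julia–Kocienski disconnection. This is the place because the sulfone 23 then carries the ring, both ring stereocentres, the disubstituted E-alkene and the methyl-bearing carbon intact from 20, and the core only has to supply an unbranched aldehyde. The forward reaction must give the E-alkene.

From 23 to 20: the C–S bond is traced to the allylic alcohol 21 through the sulfide 22, and 21 to the enone 20 by 1,2-reduction. Nothing in the ring is touched, so the ring stereocentres are bought, not made.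

From 19 to 15: 19 is the keto aldehyde obtained by double oxidation of the diol 18, itself the debenzylated form of 17. The cyclic ether 17 is the lactone 15 with C7 taken down from the carboxyl to the ether level through the lactol 16. The ketone is reduced along the way and restored in the double oxidation, which costs no extra step. The benzyl ether is chosen for the C1 chain because it survives hydride and Lewis acid and can be removed by hydrogenolysis while the molecule still has no alkene.

From 15 to 14 (key disconnection): the C1–C8 bond and the O6–C5 bond are cut together. Both rings open and the acyclic β-keto ester 14 results, with a trisubstituted C5=C8 alkene and a tert-butyl ester. Cutting here uses the natural 1,3-dicarbonyl relation at C1 and removes two rings and three stereocentres (C1, C5, C8) in one operation. The forward reaction is an oxidative radical cyclization by trivalent manganese with a divalent copper co-oxidant. It must close 6-endo, place the ester axial, and end by capture of the oxidized C5 by the ester carbonyl with loss of the tert-butyl group as the alkene.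

From 14 to 10, 11 and 13: the C1–chain bond is cut (alkylation of the keto ester 12 with the bromide 13), then the C1–C2 bond (Claisen condensation of the ester 10 with the enolate of 11). These are the most reliable ways to build a 2-substituted 3-oxo ester, and they keep the sensitive alkene out of the reacting region.

From 10 to 9: the C3–C4 bond is cut by a [3,3] disconnection (Johnson–Claisen) to the 2-substituted allylic alcohol 9. This is what fixes the alkene geometry: the chair transition state puts the C8 chain trans to the new C4 methylene, and therefore cis to Cx, as 14 requires.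

From 9 to 1 and 6: the C5–C8 bond of 9 is cut between a vinyl nucleophile and an aldehyde (Nozaki–Hiyama–Kishi), which gives the vinyl triflate 5 and the aldehyde 8. 5 comes from the methyl ketone 4, and 4 from 1 through the silyl ether 2 and the amide 3; 8 comes from 6 through 7. Cx is thus taken from the chiral pool, with the ester carbon of 1 becoming C5.

## Alternatives that were turned down

Alternative 1: The disconnection cuts C1–C8 and C4–C5 and leads to an α-substituted vinyl keto ester A1 and the nitroalkene A2. In the forward step a bifunctional cinchona amine–thiourea catalyst would add C1 of A1 to the nitroalkene carbon that becomes C8, and the nitronate would then add to the enone terminus to close the nitro cyclohexanone A3. In its favour, the absolute configuration at C1 and C8 is set by the catalyst, independently of Cx, and the fragments are simple and achiral; on this point it is stronger than the chosen route, whose absolute sense is relayed from Cx. Against it, C5 in A3 is a nitro-bearing CH. It still has to be turned into the oxygenated, fully substituted carbon with the Cx branch, by a Nef reaction and a carbonyl addition that must create C5 and Cx together, followed by a separate ether closure. An α-alkyl keto ester forming a quaternary centre with an aliphatic nitroalkene is also a poor substrate pair for hydrogen-bonding catalysis, and A1 polymerizes easily. In place of catalyst control, the chosen strategy forms C1–C8, the carbocycle, the C5–O6 bond and the bridge in one step from a precursor that already carries Cx.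

Alternative 2: The C1–C8 bond is traced back to a C2–C8 bond of the epoxy cyclopentanol A4. In the forward step BF3·OEt2 would open the 2,2-disubstituted epoxide at C1 while C8 shifts from the carbinol carbon to C1, expanding the ring to the hydroxymethyl cyclohexanone A5. In its favour, the 1,2-shift is stereospecific (inversion at C1, retention at C8), C5, C8 and Cx are already in place, and there is no radical partitioning; for the reliability of the key step itself it is the stronger proposal. Against it, all the difficulty moves into A4, a cyclopentane with contiguous C5, C8 and carbinol centres plus a stereodefined epoxide, which needs its own long stereocontrolled synthesis. Both ring bonds at the carbinol carbon (to C8 and to C3) can migrate, BF3 can also ionize the tertiary silyl ether at C5, and A5 still lacks the O6–C7 bond, which would have to be closed at a neopentyl carbon. The chosen route is shorter to its precursor and closes the ether bridge in the key step.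

Alternative 3: The disconnection cuts C5–C8 and C1–C7 and leads to the bicyclic ketal A6, in which C7 is still bound to C2 and C2 carries the C1=C8 alkene. In the forward step SnCl4 would open the ketal to a six-membered oxocarbenium ion at C5, the alkene would attack through C8, and the new C1 cation would trigger the shift of C7 from C2 to C1, giving the keto ether A7. In its favour, A7 already has C7 at the ether level and a C2 ketone, so the two reductions after the chosen key step are saved, and two rings and three stereocentres form at once, as in the chosen step; on oxidation-state economy it is stronger. Against it, the alkene on C2 has to reach C5 across the oxocarbenium ring, through a 2-oxabicyclo[2.2.2]octyl cation in which the π bond meets the cationic carbon almost in its own plane. The configuration at C8 then depends on the sense of twist and not simply on alkene geometry. The C2–O bond is tertiary and allylic and may ionize first, C5 is a fully substituted oxocarbenium carbon next to Cx, and A6 needs an enantioselectively made carbinol that is erased in the product. In exchange for two extra steps, the chosen strategy offers an acyclic precursor made by robust reactions and a ring closure with an unstrained chair geometry.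

Key step: step 10

Assumption: (1R,5S)-cis-α-irone (20) is taken as available as a single enantiomer (orris-derived material or the resolved commercial isomer mixture); where a SMILES leaves one centre undefined, the compound is a mixture of epimers at a centre that is removed later.

Step 1
Reactants: 1 methyl (2R)-3-hydroxy-2-methylpropanoate
Product: 2 methyl (2R)-3-[(tert-butyldimethylsilyl)oxy]-2-methylpropanoate
Conditions: TBSCl, imidazole, CH2Cl2, 0 °C → rt
Reagents that add atoms: tert-butyldimethylsilyl chloride, C[Si](C)(Cl)C(C)(C)C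
Why: Standard silylation of a primary alcohol; the stereocentre is not involved.

Step 2
Reactants: 2 methyl (2R)-3-[(tert-butyldimethylsilyl)oxy]-2-methylpropanoate
Product: 4 (3R)-4-[(tert-butyldimethylsilyl)oxy]-3-methylbutan-2-one, via Weinreb amide 3 (not isolated)
Conditions: MeNH(OMe)·HCl, i-PrMgCl, THF, −20 °C; then MeMgBr, −20 → 0 °C; aq. NH4Cl
Reagents that add atoms: N,O-dimethylhydroxylamine hydrochloride, CNOC.Cl; methylmagnesium bromide, C[Mg]Br
Why: The magnesium amide converts the ester into the Weinreb amide, whose chelated tetrahedral adduct with MeMgBr stops at the ketone stage; the ketone is released only on quench, so the α-centre is not epimerized.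

Step 3
Reactants: 4 (3R)-4-[(tert-butyldimethylsilyl)oxy]-3-methylbutan-2-one
Product: 5 (3R)-4-[(tert-butyldimethylsilyl)oxy]-3-methylbut-1-en-2-yl trifluoromethanesulfonate
Conditions: KN(SiMe3)2, THF, −78 °C; PhNTf2, −78 → 0 °C
Reagents that add atoms: N-phenylbis(trifluoromethanesulfonimide), O=S(=O)(N(c1ccccc1)S(=O)(=O)C(F)(F)F)C(F)(F)F
Why: Kinetic deprotonation by the bulky amide occurs at the methyl group, and O-sulfonylation gives the 2-triflyloxy-1-alkene; the methine next to the silyloxymethyl group is not deprotonated, so neither epimerization nor β-elimination should occur.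

Step 4
Reactants: 6 butane-1,4-diol
Product: 7 4-[(triisopropylsilyl)oxy]butan-1-ol
Conditions: NaH (1.0 equiv), THF, rt; TIPSCl
Reagents that add atoms: triisopropylsilyl chloride, CC(C)[Si](Cl)(C(C)C)C(C)C
Why: Monosilylation of a symmetrical diol through its sparingly soluble monosodium alkoxide.

Step 5
Reactants: 7 4-[(triisopropylsilyl)oxy]butan-1-ol
Product: 8 4-[(triisopropylsilyl)oxy]butanal
Conditions: TEMPO (cat.), PhI(OAc)2, CH2Cl2, rt
Reagents that add atoms: none
Why: Oxoammonium oxidation of a primary alcohol stops at the aldehyde and leaves the silyl ether alone.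

Step 6
Reactants: 5 (3R)-4-[(tert-butyldimethylsilyl)oxy]-3-methylbut-1-en-2-yl trifluoromethanesulfonate; 8 4-[(triisopropylsilyl)oxy]butanal
Product: 9 (2S)-1-[(tert-butyldimethylsilyl)oxy]-2-methyl-3-methylidene-7-[(triisopropylsilyl)oxy]heptan-4-ol (both C4 epimers)
Conditions: CrCl2, NiCl2 (cat.), DMF, rt
Reagents that add atoms: none
Why: Nozaki–Hiyama–Kishi coupling: nickel inserts into the vinyl triflate, the vinyl group passes to trivalent chromium and adds to the aldehyde only; the new carbinol centre is removed in step 7, so its configuration does not matter.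

Step 7
Reactants: 9 (2S)-1-[(tert-butyldimethylsilyl)oxy]-2-methyl-3-methylidene-7-[(triisopropylsilyl)oxy]heptan-4-ol
Product: 10 ethyl (4Z)-4-[(2S)-1-[(tert-butyldimethylsilyl)oxy]propan-2-yl]-8-[(triisopropylsilyl)oxy]oct-4-enoate
Conditions: MeC(OEt)3, EtCO2H (cat.), 140 °C, EtOH distilled off
Reagents that add atoms: triethyl orthoacetate, CCOC(C)(OCC)OCC
Why: Johnson–Claisen rearrangement through a chair in which the carbinol substituent is equatorial, so the C8 chain ends trans to the new C4 methylene and cis to Cx; both carbinol epimers converge on the same alkene.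

Step 8
Reactants: 10 ethyl (4Z)-4-[(2S)-1-[(tert-butyldimethylsilyl)oxy]propan-2-yl]-8-[(triisopropylsilyl)oxy]oct-4-enoate; 11 tert-butyl acetate
Product: 12 tert-butyl (6Z)-6-[(2S)-1-[(tert-butyldimethylsilyl)oxy]propan-2-yl]-3-oxo-10-[(triisopropylsilyl)oxy]dec-6-enoate
Conditions: LiN(i-Pr)2, 11 (3 equiv), THF, −78 °C; then 10, −78 → −10 °C
Reagents that add atoms: none
Why: Crossed Claisen condensation with excess lithium enolate of the tert-butyl ester; deprotonation of the product keto ester drives the acylation and the alkene and silyl ethers are not touched.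

Step 9
Reactants: 12 tert-butyl (6Z)-6-[(2S)-1-[(tert-butyldimethylsilyl)oxy]propan-2-yl]-3-oxo-10-[(triisopropylsilyl)oxy]dec-6-enoate; 13 benzyl 3-bromopropyl ether
Product: 14 tert-butyl (6Z)-2-[3-(benzyloxy)propyl]-6-[(2S)-1-[(tert-butyldimethylsilyl)oxy]propan-2-yl]-3-oxo-10-[(triisopropylsilyl)oxy]dec-6-enoate (both C2 epimers)
Conditions: NaH, THF/DMF, 0 °C; 13, NaI (cat.), 50 °C
Reagents that add atoms: none
Why: C-alkylation of the sodium enolate of a β-keto ester by a primary halide activated in the flask as the iodide; the C2 centre becomes a planar radical in step 10.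

Step 10
Reactants: 14 tert-butyl (6Z)-2-[3-(benzyloxy)propyl]-6-[(2S)-1-[(tert-butyldimethylsilyl)oxy]propan-2-yl]-3-oxo-10-[(triisopropylsilyl)oxy]dec-6-enoate
Product: 15 (1R,5R,8S)-1-[3-(benzyloxy)propyl]-5-[(2R)-1-[(tert-butyldimethylsilyl)oxy]propan-2-yl]-8-{3-[(triisopropylsilyl)oxy]propyl}-6-oxabicyclo[3.2.1]octane-2,7-dione
Conditions: Mn(OAc)3·2H2O (2.2 equiv), Cu(OAc)2·H2O (0.5 equiv), degassed AcOH, 25 °C
Reagents that add atoms: none
Why: Mn(OAc)3 forms the manganese enolate of 14 and oxidizes it to the C1 radical, an electrophilic tertiary radical between ketone and ester; the closest known reaction type is the oxidative free-radical cyclization of unsaturated β-keto esters by trivalent manganese and divalent copper that ends in a lactone. The radical closes the carbocycle 6-endo-trig onto C8, the less substituted alkene carbon, because the ketone lies inside the forming ring and a 5-exo closure would have to attack the fully substituted C5. In the chair transition state the C8 chain, which is trans to C4 on the alkene, becomes equatorial, and the flat tert-butoxycarbonyl group takes the axial site with the benzyloxypropyl chain equatorial, so C1 and C8 are set together with the ester cis to the C8 chain. Cu(OAc)2 oxidizes the tertiary C5 radical through an organocopper species of trivalent copper to the C5 cation and is regenerated by the second equivalent of Mn(OAc)3. The axial ester carbonyl oxygen, 1,3-diaxial to the vacant orbital, closes the lactone ring in a 5-exo closure onto the trigonal cation, which can only place the C5–O6 bond cis to C7, and the dialkoxycarbenium ion loses isobutene. The absolute sense comes from Cx: allylic 1,3-strain with the cis C8 chain holds the Cx–H bond in the alkene plane, so the methyl and the CH2OTBS groups cover opposite faces and the C1 radical, then O6, enter on the methyl side; the bulky axial tert-butyl ester, which passes over C5, should sharpen this choice. The step needs 6-endo regioselectivity (secured by the substitution pattern), capture of the cation instead of proton loss (secured by the axial ester and its tert-butyl leaving group) and face selectivity (secured only by the size difference at Cx, the weakest point).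

Step 11
Reactants: 15 (1R,5R,8S)-1-[3-(benzyloxy)propyl]-5-[(2R)-1-[(tert-butyldimethylsilyl)oxy]propan-2-yl]-8-{3-[(triisopropylsilyl)oxy]propyl}-6-oxabicyclo[3.2.1]octane-2,7-dione
Product: 16 (1R,5R,8S)-1-[3-(benzyloxy)propyl]-5-[(2R)-1-[(tert-butyldimethylsilyl)oxy]propan-2-yl]-8-{3-[(triisopropylsilyl)oxy]propyl}-6-oxabicyclo[3.2.1]octane-2,7-diol (epimers at C2 and C7)
Conditions: i-Bu2AlH (5 equiv), CH2Cl2, −78 °C; Rochelle salt
Reagents that add atoms: none
Why: Hydride reduction of the ketone to the carbinol and of the lactone to the lactol, whose aluminium hemiacetal is stable at −78 °C; benzyl and silyl ethers are inert, and the C2 configuration is irrelevant because the ketone is restored in step 14.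

Step 12
Reactants: 16 (1R,5R,8S)-1-[3-(benzyloxy)propyl]-5-[(2R)-1-[(tert-butyldimethylsilyl)oxy]propan-2-yl]-8-{3-[(triisopropylsilyl)oxy]propyl}-6-oxabicyclo[3.2.1]octane-2,7-diol
Product: 17 (1S,5R,8S)-1-[3-(benzyloxy)propyl]-5-[(2R)-1-[(tert-butyldimethylsilyl)oxy]propan-2-yl]-8-{3-[(triisopropylsilyl)oxy]propyl}-6-oxabicyclo[3.2.1]octan-2-ol (C2 epimers)
Conditions: Et3SiH, BF3·OEt2, CH2Cl2, −78 → −40 °C
Reagents that add atoms: none
Why: Ionic reduction of a lactol: BF3 ionizes the hemiacetal to the five-membered oxocarbenium ion (C7=O6 lies in the two-atom bridge, not at a bridgehead) and the silane delivers hydride; the C2 hydroxyl cannot reach C7 and no stereocentre changes.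

Step 13
Reactants: 17 (1S,5R,8S)-1-[3-(benzyloxy)propyl]-5-[(2R)-1-[(tert-butyldimethylsilyl)oxy]propan-2-yl]-8-{3-[(triisopropylsilyl)oxy]propyl}-6-oxabicyclo[3.2.1]octan-2-ol
Product: 18 (1S,5R,8S)-5-[(2R)-1-[(tert-butyldimethylsilyl)oxy]propan-2-yl]-1-(3-hydroxypropyl)-8-{3-[(triisopropylsilyl)oxy]propyl}-6-oxabicyclo[3.2.1]octan-2-ol (C2 epimers)
Conditions: H2 (1 atm), Pd/C, EtOAc, rt
Reagents that add atoms: none
Why: Hydrogenolysis of the benzyl ether at a stage where the molecule has no alkene; ethyl acetate as solvent avoids solvolysis of the silyl ethers.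

Step 14
Reactants: 18 (1S,5R,8S)-5-[(2R)-1-[(tert-butyldimethylsilyl)oxy]propan-2-yl]-1-(3-hydroxypropyl)-8-{3-[(triisopropylsilyl)oxy]propyl}-6-oxabicyclo[3.2.1]octan-2-ol
Product: 19 3-[(1S,5R,8S)-5-[(2R)-1-[(tert-butyldimethylsilyl)oxy]propan-2-yl]-2-oxo-8-{3-[(triisopropylsilyl)oxy]propyl}-6-oxabicyclo[3.2.1]octan-1-yl]propanal
Conditions: (COCl)2, DMSO, CH2Cl2, −78 °C; Et3N, −78 → 0 °C
Reagents that add atoms: none
Why: Swern oxidation of both alcohols; both are converted into alkoxysulfonium ions before the base is added, so no hydroxy aldehyde is present beside active oxidant and no lactol or lactone can form.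

Step 15
Reactants: 20 (3E)-4-[(1R,5S)-2,5,6,6-tetramethylcyclohex-2-en-1-yl]but-3-en-2-one
Product: 21 (3E)-4-[(1R,5S)-2,5,6,6-tetramethylcyclohex-2-en-1-yl]but-3-en-2-ol (both carbinol epimers)
Conditions: NaBH4, CeCl3·7H2O, MeOH, 0 °C
Reagents that add atoms: none
Why: Luche reduction gives clean 1,2-reduction of the enone without base, so the ring centre next to the alkene is not epimerized; the carbinol centre is lost in step 18.

Step 16
Reactants: 21 (3E)-4-[(1R,5S)-2,5,6,6-tetramethylcyclohex-2-en-1-yl]but-3-en-2-ol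
Product: 22 1-phenyl-5-{[(3E)-4-[(1R,5S)-2,5,6,6-tetramethylcyclohex-2-en-1-yl]but-3-en-2-yl]sulfanyl}-1H-tetrazole (epimers at the sulfur-bearing carbon)
Conditions: 1-phenyl-1H-tetrazole-5-thiol, PPh3, DIAD, THF, 0 °C → rt
Reagents that add atoms: 1-phenyl-1H-tetrazole-5-thiol, Sc1nnnn1-c1ccccc1
Why: Mitsunobu thioetherification of a secondary allylic alcohol; direct substitution is favoured because the transposed position is next to the hindered ring carbon.

Step 17
Reactants: 22 1-phenyl-5-{[(3E)-4-[(1R,5S)-2,5,6,6-tetramethylcyclohex-2-en-1-yl]but-3-en-2-yl]sulfanyl}-1H-tetrazole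
Product: 23 1-phenyl-5-{[(3E)-4-[(1R,5S)-2,5,6,6-tetramethylcyclohex-2-en-1-yl]but-3-en-2-yl]sulfonyl}-1H-tetrazole (epimers at the sulfur-bearing carbon)
Conditions: H2O2 (30% aq.), (NH4)6Mo7O24·4H2O (cat.), EtOH, 0 °C → rt
Reagents that add atoms: hydrogen peroxide, OO
Why: Molybdate-catalysed peroxide oxidation is selective for sulfur over the two alkenes.

Step 18
Reactants: 19 3-[(1S,5R,8S)-5-[(2R)-1-[(tert-butyldimethylsilyl)oxy]propan-2-yl]-2-oxo-8-{3-[(triisopropylsilyl)oxy]propyl}-6-oxabicyclo[3.2.1]octan-1-yl]propanal; 23 1-phenyl-5-{[(3E)-4-[(1R,5S)-2,5,6,6-tetramethylcyclohex-2-en-1-yl]but-3-en-2-yl]sulfonyl}-1H-tetrazole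
Product: 24 (1S,5R,8S)-5-[(2R)-1-[(tert-butyldimethylsilyl)oxy]propan-2-yl]-1-[(3E,5E)-4-methyl-6-[(1R,5S)-2,5,6,6-tetramethylcyclohex-2-en-1-yl]hexa-3,5-dien-1-yl]-8-{3-[(triisopropylsilyl)oxy]propyl}-6-oxabicyclo[3.2.1]octan-2-one
Conditions: 23 (1.3 equiv), KN(SiMe3)2, THF, −78 °C; then 19, −78 °C → rt
Reagents that add atoms: none
Why: Julia–Kocienski olefination: the allylic sulfonyl anion adds through its α-carbon to the aldehyde, Smiles transfer of the tetrazole and loss of SO2 give the trisubstituted alkene; the E isomer, which keeps the diene planar, is expected to predominate. The C2 ketone is flanked by the quaternary C1 and should not compete with the aldehyde.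

Step 19
Reactants: 24 (1S,5R,8S)-5-[(2R)-1-[(tert-butyldimethylsilyl)oxy]propan-2-yl]-1-[(3E,5E)-4-methyl-6-[(1R,5S)-2,5,6,6-tetramethylcyclohex-2-en-1-yl]hexa-3,5-dien-1-yl]-8-{3-[(triisopropylsilyl)oxy]propyl}-6-oxabicyclo[3.2.1]octan-2-one
Product: 25 (1S,2S,5R,8S)-5-[(2R)-1-[(tert-butyldimethylsilyl)oxy]propan-2-yl]-2-methyl-1-[(3E,5E)-4-methyl-6-[(1R,5S)-2,5,6,6-tetramethylcyclohex-2-en-1-yl]hexa-3,5-dien-1-yl]-8-{3-[(triisopropylsilyl)oxy]propyl}-6-oxabicyclo[3.2.1]octan-2-ol
Conditions: AlMe3 (4 equiv), toluene, −20 °C → rt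
Reagents that add atoms: trimethylaluminium, C[Al](C)C
Why: Carbonyl addition of excess AlMe3 in a hydrocarbon solvent, where a second AlMe3 delivers methyl to the aluminium-complexed ketone, the reagent combination known for axial attack on cyclohexanones. Equatorial attack would force the complexed oxygen past the equatorial C1 chain and meets the inward hydrogen of C7, so methyl should enter axially, anti to the C7 bridge, which gives the (2S) carbinol with the hydroxyl equatorial.

Step 20
Reactants: 25 (1S,2S,5R,8S)-5-[(2R)-1-[(tert-butyldimethylsilyl)oxy]propan-2-yl]-2-methyl-1-[(3E,5E)-4-methyl-6-[(1R,5S)-2,5,6,6-tetramethylcyclohex-2-en-1-yl]hexa-3,5-dien-1-yl]-8-{3-[(triisopropylsilyl)oxy]propyl}-6-oxabicyclo[3.2.1]octan-2-ol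
Product: 26 (1S,2S,5R,8S)-5-[(2R)-1-hydroxypropan-2-yl]-2-methyl-1-[(3E,5E)-4-methyl-6-[(1R,5S)-2,5,6,6-tetramethylcyclohex-2-en-1-yl]hexa-3,5-dien-1-yl]-8-{3-[(triisopropylsilyl)oxy]propyl}-6-oxabicyclo[3.2.1]octan-2-ol
Conditions: CSA (cat.), MeOH/CH2Cl2, 0 °C
Reagents that add atoms: none
Why: Acid-catalysed methanolysis cleaves a primary tert-butyldimethylsilyl ether much faster than a primary triisopropylsilyl ether, because attack at silicon is governed by the bulk on silicon; diene and tertiary alcohol tolerate the mild acid.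

Step 21
Reactants: 26 (1S,2S,5R,8S)-5-[(2R)-1-hydroxypropan-2-yl]-2-methyl-1-[(3E,5E)-4-methyl-6-[(1R,5S)-2,5,6,6-tetramethylcyclohex-2-en-1-yl]hexa-3,5-dien-1-yl]-8-{3-[(triisopropylsilyl)oxy]propyl}-6-oxabicyclo[3.2.1]octan-2-ol
Product: 27 (2S)-2-[(1S,2S,5R,8S)-2-hydroxy-2-methyl-1-[(3E,5E)-4-methyl-6-[(1R,5S)-2,5,6,6-tetramethylcyclohex-2-en-1-yl]hexa-3,5-dien-1-yl]-8-{3-[(triisopropylsilyl)oxy]propyl}-6-oxabicyclo[3.2.1]octan-5-yl]propanal
Conditions: Dess–Martin periodinane, NaHCO3, CH2Cl2, 0 °C → rt
Reagents that add atoms: none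
Why: Dess–Martin oxidation of the only primary alcohol; the tertiary alcohol cannot be oxidized and the buffer keeps the new α-stereocentre from epimerizing.

Step 22
Reactants: 27 (2S)-2-[(1S,2S,5R,8S)-2-hydroxy-2-methyl-1-[(3E,5E)-4-methyl-6-[(1R,5S)-2,5,6,6-tetramethylcyclohex-2-en-1-yl]hexa-3,5-dien-1-yl]-8-{3-[(triisopropylsilyl)oxy]propyl}-6-oxabicyclo[3.2.1]octan-5-yl]propanal
Product: 28 (2S)-2-[(1S,2S,5R,8S)-2-hydroxy-8-(3-hydroxypropyl)-2-methyl-1-[(3E,5E)-4-methyl-6-[(1R,5S)-2,5,6,6-tetramethylcyclohex-2-en-1-yl]hexa-3,5-dien-1-yl]-6-oxabicyclo[3.2.1]octan-5-yl]propanal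
Conditions: HF·pyridine, pyridine, THF, 0 °C → rt
Reagents that add atoms: none
Why: Fluoride-mediated desilylation under buffered, weakly acidic conditions, which do not enolize the aldehyde next to the quaternary C5 and leave the diene untouched.

## Compound list

1 | methyl (2R)-3-hydroxy-2-methylpropanoate | COC(=O)[C@H](C)CO | starting material
2 | methyl (2R)-3-[(tert-butyldimethylsilyl)oxy]-2-methylpropanoate | COC(=O)[C@H](C)CO[Si](C)(C)C(C)(C)C | intermediate
3 | (2R)-3-[(tert-butyldimethylsilyl)oxy]-N-methoxy-N,2-dimethylpropanamide | CON(C)C(=O)[C@H](C)CO[Si](C)(C)C(C)(C)C | intermediate (not isolated)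
4 | (3R)-4-[(tert-butyldimethylsilyl)oxy]-3-methylbutan-2-one | CC(=O)[C@H](C)CO[Si](C)(C)C(C)(C)C | intermediate
5 | (3R)-4-[(tert-butyldimethylsilyl)oxy]-3-methylbut-1-en-2-yl trifluoromethanesulfonate | C=C(OS(=O)(=O)C(F)(F)F)[C@H](C)CO[Si](C)(C)C(C)(C)C | intermediate
6 | butane-1,4-diol | OCCCCO | starting material
7 | 4-[(triisopropylsilyl)oxy]butan-1-ol | OCCCCO[Si](C(C)C)(C(C)C)C(C)C | intermediate
8 | 4-[(triisopropylsilyl)oxy]butanal | O=CCCCO[Si](C(C)C)(C(C)C)C(C)C | intermediate
9 | (2S)-1-[(tert-butyldimethylsilyl)oxy]-2-methyl-3-methylidene-7-[(triisopropylsilyl)oxy]heptan-4-ol (C4 epimers) | C=C([C@H](C)CO[Si](C)(C)C(C)(C)C)C(O)CCCO[Si](C(C)C)(C(C)C)C(C)C | intermediate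
10 | ethyl (4Z)-4-[(2S)-1-[(tert-butyldimethylsilyl)oxy]propan-2-yl]-8-[(triisopropylsilyl)oxy]oct-4-enoate | CCOC(=O)CC/C(=C/CCCO[Si](C(C)C)(C(C)C)C(C)C)[C@H](C)CO[Si](C)(C)C(C)(C)C | intermediate
11 | tert-butyl acetate | CC(=O)OC(C)(C)C | starting material
12 | tert-butyl (6Z)-6-[(2S)-1-[(tert-butyldimethylsilyl)oxy]propan-2-yl]-3-oxo-10-[(triisopropylsilyl)oxy]dec-6-enoate | CC(C)(C)OC(=O)CC(=O)CC/C(=C/CCCO[Si](C(C)C)(C(C)C)C(C)C)[C@H](C)CO[Si](C)(C)C(C)(C)C | intermediate
13 | benzyl 3-bromopropyl ether | BrCCCOCc1ccccc1 | starting material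
14 | tert-butyl (6Z)-2-[3-(benzyloxy)propyl]-6-[(2S)-1-[(tert-butyldimethylsilyl)oxy]propan-2-yl]-3-oxo-10-[(triisopropylsilyl)oxy]dec-6-enoate (C2 epimers) | CC(C)(C)OC(=O)C(CCCOCc1ccccc1)C(=O)CC/C(=C/CCCO[Si](C(C)C)(C(C)C)C(C)C)[C@H](C)CO[Si](C)(C)C(C)(C)C | intermediate
15 | (1R,5R,8S)-1-[3-(benzyloxy)propyl]-5-[(2R)-1-[(tert-butyldimethylsilyl)oxy]propan-2-yl]-8-{3-[(triisopropylsilyl)oxy]propyl}-6-oxabicyclo[3.2.1]octane-2,7-dione | C(c1ccccc1)OCCC[C@]12C(=O)O[C@]([C@H](C)CO[Si](C)(C)C(C)(C)C)(CCC1=O)[C@H]2CCCO[Si](C(C)C)(C(C)C)C(C)C | intermediate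
16 | (1R,5R,8S)-1-[3-(benzyloxy)propyl]-5-[(2R)-1-[(tert-butyldimethylsilyl)oxy]propan-2-yl]-8-{3-[(triisopropylsilyl)oxy]propyl}-6-oxabicyclo[3.2.1]octane-2,7-diol (epimers at C2 and C7) | C(c1ccccc1)OCCC[C@]12C(O)O[C@]([C@H](C)CO[Si](C)(C)C(C)(C)C)(CCC1O)[C@H]2CCCO[Si](C(C)C)(C(C)C)C(C)C | intermediate
17 | (1S,5R,8S)-1-[3-(benzyloxy)propyl]-5-[(2R)-1-[(tert-butyldimethylsilyl)oxy]propan-2-yl]-8-{3-[(triisopropylsilyl)oxy]propyl}-6-oxabicyclo[3.2.1]octan-2-ol (C2 epimers) | C(c1ccccc1)OCCC[C@]12CO[C@]([C@H](C)CO[Si](C)(C)C(C)(C)C)(CCC1O)[C@H]2CCCO[Si](C(C)C)(C(C)C)C(C)C | intermediate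
18 | (1S,5R,8S)-5-[(2R)-1-[(tert-butyldimethylsilyl)oxy]propan-2-yl]-1-(3-hydroxypropyl)-8-{3-[(triisopropylsilyl)oxy]propyl}-6-oxabicyclo[3.2.1]octan-2-ol (C2 epimers) | OCCC[C@]12CO[C@]([C@H](C)CO[Si](C)(C)C(C)(C)C)(CCC1O)[C@H]2CCCO[Si](C(C)C)(C(C)C)C(C)C | intermediate
19 | 3-[(1S,5R,8S)-5-[(2R)-1-[(tert-butyldimethylsilyl)oxy]propan-2-yl]-2-oxo-8-{3-[(triisopropylsilyl)oxy]propyl}-6-oxabicyclo[3.2.1]octan-1-yl]propanal | O=CCC[C@]12CO[C@]([C@H](C)CO[Si](C)(C)C(C)(C)C)(CCC1=O)[C@H]2CCCO[Si](C(C)C)(C(C)C)C(C)C | intermediate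
20 | (3E)-4-[(1R,5S)-2,5,6,6-tetramethylcyclohex-2-en-1-yl]but-3-en-2-one (cis-α-irone) | CC1=CC[C@H](C)C(C)(C)[C@@H]1/C=C/C(C)=O | starting material
21 | (3E)-4-[(1R,5S)-2,5,6,6-tetramethylcyclohex-2-en-1-yl]but-3-en-2-ol (carbinol epimers) | CC1=CC[C@H](C)C(C)(C)[C@@H]1/C=C/C(C)O | intermediate
22 | 1-phenyl-5-{[(3E)-4-[(1R,5S)-2,5,6,6-tetramethylcyclohex-2-en-1-yl]but-3-en-2-yl]sulfanyl}-1H-tetrazole (epimers at the sulfur-bearing carbon) | CC1=CC[C@H](C)C(C)(C)[C@@H]1/C=C/C(C)Sc2nnnn2-c2ccccc2 | intermediate
23 | 1-phenyl-5-{[(3E)-4-[(1R,5S)-2,5,6,6-tetramethylcyclohex-2-en-1-yl]but-3-en-2-yl]sulfonyl}-1H-tetrazole (epimers at the sulfur-bearing carbon) | CC1=CC[C@H](C)C(C)(C)[C@@H]1/C=C/C(C)S(=O)(=O)c2nnnn2-c2ccccc2 | intermediate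
24 | (1S,5R,8S)-5-[(2R)-1-[(tert-butyldimethylsilyl)oxy]propan-2-yl]-1-[(3E,5E)-4-methyl-6-[(1R,5S)-2,5,6,6-tetramethylcyclohex-2-en-1-yl]hexa-3,5-dien-1-yl]-8-{3-[(triisopropylsilyl)oxy]propyl}-6-oxabicyclo[3.2.1]octan-2-one | CC1=CC[C@H](C)C(C)(C)[C@@H]1/C=C/C(C)=C/CC[C@]12CO[C@]([C@H](C)CO[Si](C)(C)C(C)(C)C)(CCC1=O)[C@H]2CCCO[Si](C(C)C)(C(C)C)C(C)C | intermediate
25 | (1S,2S,5R,8S)-5-[(2R)-1-[(tert-butyldimethylsilyl)oxy]propan-2-yl]-2-methyl-1-[(3E,5E)-4-methyl-6-[(1R,5S)-2,5,6,6-tetramethylcyclohex-2-en-1-yl]hexa-3,5-dien-1-yl]-8-{3-[(triisopropylsilyl)oxy]propyl}-6-oxabicyclo[3.2.1]octan-2-ol | CC1=CC[C@H](C)C(C)(C)[C@@H]1/C=C/C(C)=C/CC[C@]12CO[C@]([C@H](C)CO[Si](C)(C)C(C)(C)C)(CC[C@]1(C)O)[C@H]2CCCO[Si](C(C)C)(C(C)C)C(C)C | intermediate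
26 | (1S,2S,5R,8S)-5-[(2R)-1-hydroxypropan-2-yl]-2-methyl-1-[(3E,5E)-4-methyl-6-[(1R,5S)-2,5,6,6-tetramethylcyclohex-2-en-1-yl]hexa-3,5-dien-1-yl]-8-{3-[(triisopropylsilyl)oxy]propyl}-6-oxabicyclo[3.2.1]octan-2-ol | CC1=CC[C@H](C)C(C)(C)[C@@H]1/C=C/C(C)=C/CC[C@]12CO[C@]([C@H](C)CO)(CC[C@]1(C)O)[C@H]2CCCO[Si](C(C)C)(C(C)C)C(C)C | intermediate
27 | (2S)-2-[(1S,2S,5R,8S)-2-hydroxy-2-methyl-1-[(3E,5E)-4-methyl-6-[(1R,5S)-2,5,6,6-tetramethylcyclohex-2-en-1-yl]hexa-3,5-dien-1-yl]-8-{3-[(triisopropylsilyl)oxy]propyl}-6-oxabicyclo[3.2.1]octan-5-yl]propanal | CC1=CC[C@H](C)C(C)(C)[C@@H]1/C=C/C(C)=C/CC[C@]12CO[C@]([C@H](C)C=O)(CC[C@]1(C)O)[C@H]2CCCO[Si](C(C)C)(C(C)C)C(C)C | intermediate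
28 | (2S)-2-[(1S,2S,5R,8S)-2-hydroxy-8-(3-hydroxypropyl)-2-methyl-1-[(3E,5E)-4-methyl-6-[(1R,5S)-2,5,6,6-tetramethylcyclohex-2-en-1-yl]hexa-3,5-dien-1-yl]-6-oxabicyclo[3.2.1]octan-5-yl]propanal | CC1=CC[C@H](C)C(C)(C)[C@@H]1/C=C/C(C)=C/CC[C@]12CO[C@]([C@H](C)C=O)(CC[C@]1(C)O)[C@H]2CCCO | target

## Step count and least certain steps

Total: 22 steps. Longest linear sequence: 17 steps (from 1 through steps 1–3, 6–14 and 18–22).

Step 10 (key step). The most likely failure is that the oxidized C5 centre loses a proton instead of being captured by the ester, because copper-mediated oxidation of alkyl radicals normally ends in alkenes and lactone capture has to outrun it. The second concern is incomplete face discrimination by Cx, since a methyl and a silyloxymethyl group differ only moderately in size; the unwanted isomer would be a separable diastereomer of 15, and a larger silyl group on the Cx oxygen is the handle for it. Fallback for the termination: set out from 14 and decouple ring closure from lactonization. The same oxidants in ethanol should stop at the alkene, giving tert-butyl (1R,6R)-1-[3-(benzyloxy)propyl]-5-[(2S)-1-[(tert-butyldimethylsilyl)oxy]propan-2-yl]-2-oxo-6-{3-[(triisopropylsilyl)oxy]propyl}cyclohex-4-ene-1-carboxylate F1, in which C1 and C8 are already set. Iodolactonization (I2, NaHCO3, MeCN), in which the tert-butyl ester acts as the internal nucleophile and loses isobutene, should then give the iodolactone (1R,4S,5R,8S)-1-[3-(benzyloxy)propyl]-5-[(2R)-1-[(tert-butyldimethylsilyl)oxy]propan-2-yl]-4-iodo-8-{3-[(triisopropylsilyl)oxy]propyl}-6-oxabicyclo[3.2.1]octane-2,7-dione F2. Radical deiodination (Bu3SnH, AIBN, toluene, 80 °C) returns to the route at 15.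

Step 12. The risk is Lewis-acid damage during the ionic reduction: loss of the tert-butyldimethylsilyl ether, or interception of the oxocarbenium ion by the benzyl ether oxygen of the C1 chain through a six-membered oxonium ion. Fallback without an oxocarbenium ion: set out from 15 and reduce it fully with LiAlH4 to the triol (1R,2S,3S)-3-[3-(benzyloxy)propyl]-1-[(2R)-1-[(tert-butyldimethylsilyl)oxy]propan-2-yl]-3-(hydroxymethyl)-2-{3-[(triisopropylsilyl)oxy]propyl}cyclohexane-1,4-diol F3. Catalytic CSA in dry CH2Cl2 should then close the ether by ionization of the tertiary C5 hydroxyl and capture by the primary C7 hydroxyl, the known cyclodehydration of 1,4-diols with a tertiary carbinol, which returns to the route at 17.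

Step 18. The risk is poor E/Z control at the new trisubstituted alkene (and some attack through the γ-carbon of the allylic anion), because secondary allylic sulfones give less predictable geometry than primary alkyl ones. Fallback with the geometry fixed at an isolable stage (Horner–Wittig): set out from 21 and convert it (PPh3, CCl4) into the chloride (1E)-3-chloro-1-[(1R,5S)-2,5,6,6-tetramethylcyclohex-2-en-1-yl]but-1-ene F4. Displacement with Ph2P(O)H and KN(SiMe3)2 gives diphenyl{(3E)-4-[(1R,5S)-2,5,6,6-tetramethylcyclohex-2-en-1-yl]but-3-en-2-yl}phosphine oxide F5. Its lithio derivative (n-BuLi, THF, −78 °C) is added to 19, and the diastereomeric adducts are separated to give the β-hydroxy phosphine oxide (1S,5R,8S)-5-[(2R)-1-[(tert-butyldimethylsilyl)oxy]propan-2-yl]-1-{(5E)-4-(diphenylphosphoryl)-3-hydroxy-4-methyl-6-[(1R,5S)-2,5,6,6-tetramethylcyclohex-2-en-1-yl]hex-5-en-1-yl}-8-{3-[(triisopropylsilyl)oxy]propyl}-6-oxabicyclo[3.2.1]octan-2-one F6. Stereospecific syn elimination of the appropriate diastereomer (NaH, DMF) returns to the route at 24.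

Step 19. The risk is methyl delivery from the equatorial face, which would give the C2 epimer. Both faces of the ketone are flanked (the axial one by the inward hydrogen on C8, the equatorial one by the C7 methylene), and the axial preference of excess AlMe3 is carried over from simple cyclohexanones. Fallback with a different stereochemical determinant: set out from 24 and add dimethylsulfonium methylide (Me3SI, KN(SiMe3)2, THF, −10 °C), the small, irreversibly adding one-carbon nucleophile with the strongest axial preference. This should give the spiro-epoxide (1S,2S,5R,8S)-5-[(2R)-1-[(tert-butyldimethylsilyl)oxy]propan-2-yl]-1-[(3E,5E)-4-methyl-6-[(1R,5S)-2,5,6,6-tetramethylcyclohex-2-en-1-yl]hexa-3,5-dien-1-yl]-8-{3-[(triisopropylsilyl)oxy]propyl}spiro[6-oxabicyclo[3.2.1]octane-2,2'-oxirane] F7, with the oxygen equatorial. Opening at the methylene with LiBHEt3 returns to the route at 25. The reversible sulfoxonium ylide would give the other spiro-epoxide if the faces turn out to be reversed.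

## Further compounds

F1 | step 10 | tert-butyl (1R,6R)-1-[3-(benzyloxy)propyl]-5-[(2S)-1-[(tert-butyldimethylsilyl)oxy]propan-2-yl]-2-oxo-6-{3-[(triisopropylsilyl)oxy]propyl}cyclohex-4-ene-1-carboxylate | CC(C)(C)OC(=O)[C@@]1(CCCOCc2ccccc2)C(=O)CC=C([C@H](C)CO[Si](C)(C)C(C)(C)C)[C@H]1CCCO[Si](C(C)C)(C(C)C)C(C)C
F2 | step 10 | (1R,4S,5R,8S)-1-[3-(benzyloxy)propyl]-5-[(2R)-1-[(tert-butyldimethylsilyl)oxy]propan-2-yl]-4-iodo-8-{3-[(triisopropylsilyl)oxy]propyl}-6-oxabicyclo[3.2.1]octane-2,7-dione | C(c1ccccc1)OCCC[C@]12C(=O)O[C@]([C@H](C)CO[Si](C)(C)C(C)(C)C)([C@@H](I)CC1=O)[C@H]2CCCO[Si](C(C)C)(C(C)C)C(C)C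
F3 | step 12 | (1R,2S,3S)-3-[3-(benzyloxy)propyl]-1-[(2R)-1-[(tert-butyldimethylsilyl)oxy]propan-2-yl]-3-(hydroxymethyl)-2-{3-[(triisopropylsilyl)oxy]propyl}cyclohexane-1,4-diol (C4 epimers) | C(c1ccccc1)OCCC[C@]1(CO)C(O)CC[C@](O)([C@H](C)CO[Si](C)(C)C(C)(C)C)[C@H]1CCCO[Si](C(C)C)(C(C)C)C(C)C
F4 | step 18 | (1E)-3-chloro-1-[(1R,5S)-2,5,6,6-tetramethylcyclohex-2-en-1-yl]but-1-ene (epimers at the chlorine-bearing carbon) | CC1=CC[C@H](C)C(C)(C)[C@@H]1/C=C/C(C)Cl
F5 | step 18 | diphenyl{(3E)-4-[(1R,5S)-2,5,6,6-tetramethylcyclohex-2-en-1-yl]but-3-en-2-yl}phosphine oxide (epimers at the phosphorus-bearing carbon) | CC1=CC[C@H](C)C(C)(C)[C@@H]1/C=C/C(C)P(=O)(c2ccccc2)c2ccccc2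
F6 | step 18 | (1S,5R,8S)-5-[(2R)-1-[(tert-butyldimethylsilyl)oxy]propan-2-yl]-1-{(5E)-4-(diphenylphosphoryl)-3-hydroxy-4-methyl-6-[(1R,5S)-2,5,6,6-tetramethylcyclohex-2-en-1-yl]hex-5-en-1-yl}-8-{3-[(triisopropylsilyl)oxy]propyl}-6-oxabicyclo[3.2.1]octan-2-one (the separated diastereomer that eliminates to the E-alkene) | CC1=CC[C@H](C)C(C)(C)[C@@H]1/C=C/C(C)(P(=O)(c2ccccc2)c2ccccc2)C(O)CC[C@]12CO[C@]([C@H](C)CO[Si](C)(C)C(C)(C)C)(CCC1=O)[C@H]2CCCO[Si](C(C)C)(C(C)C)C(C)C
F7 | step 19 | (1S,2S,5R,8S)-5-[(2R)-1-[(tert-butyldimethylsilyl)oxy]propan-2-yl]-1-[(3E,5E)-4-methyl-6-[(1R,5S)-2,5,6,6-tetramethylcyclohex-2-en-1-yl]hexa-3,5-dien-1-yl]-8-{3-[(triisopropylsilyl)oxy]propyl}spiro[6-oxabicyclo[3.2.1]octane-2,2'-oxirane] | CC1=CC[C@H](C)C(C)(C)[C@@H]1/C=C/C(C)=C/CC[C@]12CO[C@]([C@H](C)CO[Si](C)(C)C(C)(C)C)(CC[C@]13OC3)[C@H]2CCCO[Si](C(C)C)(C(C)C)C(C)C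
A1 | alternative 1 | methyl 2-[3-(benzyloxy)propyl]-3-oxopent-4-enoate | COC(=O)C(CCCOCc1ccccc1)C(=O)C=C
A2 | alternative 1 | triisopropyl{[(4E)-5-nitropent-4-en-1-yl]oxy}silane | O=[N+]([O-])/C=C/CCCO[Si](C(C)C)(C(C)C)C(C)C
A3 | alternative 1 | methyl (1R,5S,6S)-1-[3-(benzyloxy)propyl]-5-nitro-2-oxo-6-{3-[(triisopropylsilyl)oxy]propyl}cyclohexane-1-carboxylate | COC(=O)[C@@]1(CCCOCc2ccccc2)C(=O)CC[C@H]([N+](=O)[O-])[C@H]1CCCO[Si](C(C)C)(C(C)C)C(C)C
A4 | alternative 2 | 1-{2-[3-(benzyloxy)propyl]oxiran-2-yl}-3-[1-[(tert-butyldimethylsilyl)oxy]propan-2-yl]-3-[(triethylsilyl)oxy]-2-{3-[(triisopropylsilyl)oxy]propyl}cyclopentan-1-ol (configuration as in the SMILES; carbinol centre either epimer) | OC1(CC[C@](O[Si](CC)(CC)CC)([C@H](C)CO[Si](C)(C)C(C)(C)C)[C@H]1CCCO[Si](C(C)C)(C(C)C)C(C)C)[C@@]2(CCCOCc3ccccc3)CO2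
A5 | alternative 2 | (2S,3S,4R)-2-[3-(benzyloxy)propyl]-4-[(2R)-1-[(tert-butyldimethylsilyl)oxy]propan-2-yl]-2-(hydroxymethyl)-4-[(triethylsilyl)oxy]-3-{3-[(triisopropylsilyl)oxy]propyl}cyclohexan-1-one | OC[C@@]1(CCCOCc2ccccc2)C(=O)CC[C@](O[Si](CC)(CC)CC)([C@H](C)CO[Si](C)(C)C(C)(C)C)[C@H]1CCCO[Si](C(C)C)(C(C)C)C(C)C
A6 | alternative 3 | (4E)-4-{1-[1-[(tert-butyldimethylsilyl)oxy]propan-2-yl]-2,7-dioxabicyclo[2.2.1]heptan-4-yl}-8-[(triisopropylsilyl)oxy]oct-4-en-1-yl 2,2-dimethylpropanoate (configuration as in the SMILES) | [C@@]12(O[C@](CC1)(OC2)[C@H](C)CO[Si](C)(C)C(C)(C)C)/C(CCCOC(=O)C(C)(C)C)=C/CCCO[Si](C(C)C)(C(C)C)C(C)C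
A7 | alternative 3 | 3-[(1S,5R,8S)-5-[(2R)-1-[(tert-butyldimethylsilyl)oxy]propan-2-yl]-2-oxo-8-{3-[(triisopropylsilyl)oxy]propyl}-6-oxabicyclo[3.2.1]octan-1-yl]propyl 2,2-dimethylpropanoate | CC(C)(C)C(=O)OCCC[C@]12CO[C@]([C@H](C)CO[Si](C)(C)C(C)(C)C)(CCC1=O)[C@H]2CCCO[Si](C(C)C)(C(C)C)C(C)C
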